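**Retrosynthetic overview**

1. Last ring, the dihydrofuran C4a–O5–C5a–C9a–C9b (dibenzofuran numbering). C4a–O5 lies β to the C3 ketone, and C9b, γ to it, carries the ortho-oxygenated aryl ring, so this ring is the retron of a 5-exo oxa-Michael addition. Cutting O5–C4a and adding H2 leaves an achiral macrocyclic 4-aryl-4-alkenylcyclohexanone with a mirror plane through C3=O and C9b, whose two CH2CH2 arms are enantiotopic. Forward, one desymmetrising desaturation makes the enone and sets C9b, and the phenol closes the ring and sets C4a.
2. 20-membered ring: the N–CH2 bond of the spermidine secondary amine, by intramolecular reductive amination of an amino aldehyde, so no nitrogen protecting group outlives the ring closure.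
3. Z-enamides: on the quaternary-carbon side by Still–Gennari-type olefination of a lactol with a phosphonoacetamide; on the aryl side by Suzuki–Miyaura coupling with a (Z)-3-iodoacrylamide.
4. Quaternary carbon and cyclohexanone ring: double Michael addition/Dieckmann condensation of an arylacetonitrile with methyl acrylate; a spiro-lactone (temporary ring) masks the phenol and stores the aldehyde carbon.
5. Order of ring formation: benzene (purchased) → cyclohexanone → temporary lactone (opened again) → macrocycle → dihydrofuran.

Key step: step 12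

Remark: both amide-conjugated C=C bonds of the target are cis (Z) as drawn and are built as such; the trifluoroethyl phosphonoacetic acid of step 5 is assumed to be a catalogue compound (otherwise it is made from its commercial methyl ester).

**Route**

Step 1
Reactants: 1 2-(5-bromo-2-methoxyphenyl)acetonitrile; 2 methyl acrylate (2.2 equiv)
Product: 4 methyl 5-(5-bromo-2-methoxyphenyl)-5-cyano-2-oxocyclohexane-1-carboxylate (racemic keto–enol mixture), via bis-Michael diester 3 (not isolated)
Conditions: t-BuOK (2.5 equiv), THF, 0 °C → rt; aq. HCl quench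
Reagents that add atoms: none
Why: double Michael addition of the benzylic nitrile anion to the acrylate followed in the same flask by Dieckmann condensation should build the cyclohexanone ring and the quaternary carbon; the stereocentres of 4 are lost in step 2.

Step 2
Reactants: 4 methyl 5-(5-bromo-2-methoxyphenyl)-5-cyano-2-oxocyclohexane-1-carboxylate
Product: 7 5-bromo-2H-spiro[benzofuran-3,1'-cyclohexane]-2,4'-dione, via cyano ketone 5 (not isolated), via iminolactone 6 (not isolated)
Conditions: 48% aq. HBr, AcOH, reflux
Reagents that add atoms: water, O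
Why: acid hydrolysis/decarboxylation of the β-keto ester, HBr cleavage of the aryl methyl ether and Pinner-type addition of the freed phenol to the neighbouring nitrile, then hydrolysis of the iminolactone, should give the gem-disubstituted lactone, a temporary ring that masks the phenol and the future aldehyde carbon.

Step 3
Reactants: 7 5-bromo-2H-spiro[benzofuran-3,1'-cyclohexane]-2,4'-dione
Product: 8 5-bromo-2H-dispiro[benzofuran-3,1'-cyclohexane-4',2''-[1,3]dioxolan]-2-one
Conditions: ethylene glycol (3 equiv), p-TsOH·H2O (5 mol%), toluene, reflux, Dean–Stark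
Reagents that add atoms: ethylene glycol, OCCO
Why: standard acid-catalysed ketalisation with azeotropic removal of water; the five-membered aryl lactone re-closes under these conditions if it opens transiently (Thorpe–Ingold effect).

Step 4
Reactants: 8 5-bromo-2H-dispiro[benzofuran-3,1'-cyclohexane-4',2''-[1,3]dioxolan]-2-one
Product: 9 5-bromo-2H-dispiro[benzofuran-3,1'-cyclohexane-4',2''-[1,3]dioxolan]-2-ol (racemic lactol)
Conditions: DIBAL-H (1.2 equiv), CH2Cl2, −78 °C; Rochelle salt work-up
Reagents that add atoms: none
Why: partial reduction of a lactone to the lactol, the cyclic aluminium hemiacetal being held closed at −78 °C by the adjacent quaternary centre; the hemiacetal centre is racemic and disappears in step 6.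

Step 5
Reactants: 10 [bis(2,2,2-trifluoroethoxy)phosphoryl]acetic acid; 11 3,3-diethoxypropan-1-amine
Product: 12 2-[bis(2,2,2-trifluoroethoxy)phosphoryl]-N-(3,3-diethoxypropyl)acetamide
Conditions: EDC·HCl, HOBt, CH2Cl2, 0 °C → rt; NaHCO3 wash
Reagents that add atoms: none
Why: carbodiimide amide coupling with pre-activation of the acid; the acetal survives the non-acidic work-up.

Step 6
Reactants: 9 racemic lactol; 12 2-[bis(2,2,2-trifluoroethoxy)phosphoryl]-N-(3,3-diethoxypropyl)acetamide (1.3 equiv)
Product: 14 tert-butyl 4-bromo-2-{8-[(Z)-3-[(3,3-diethoxypropyl)amino]-3-oxoprop-1-enyl]-1,4-dioxaspiro[4.5]decan-8-yl}phenyl carbonate, via potassium phenoxide 13 (not isolated)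
Conditions: KHMDS (1.0 equiv on 9; 1.3 equiv on 12), 18-crown-6, THF, −78 → −30 °C; then Boc2O (1.5 equiv), −30 → 0 °C
Reagents that add atoms: di-tert-butyl dicarbonate, CC(C)(C)OC(=O)OC(=O)OC(C)(C)C
Why: Still–Gennari-type Z-selective Horner–Wadsworth–Emmons olefination of the aldehyde released from the lactol alkoxide (kinetic control by the electron-poor phosphonate, reinforced by the bulky α-quaternary aldehyde), with the freed phenoxide capped in the same flask as its tert-butyl carbonate so that it cannot add to the new acrylamide.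

Step 7
Reactants: 14 aryl bromide carbonate
Product: 15 tert-butyl 2-{8-[(Z)-3-[(3,3-diethoxypropyl)amino]-3-oxoprop-1-enyl]-1,4-dioxaspiro[4.5]decan-8-yl}-4-(4,4,5,5-tetramethyl-1,3,2-dioxaborolan-2-yl)phenyl carbonate
Conditions: B2pin2 (1.2 equiv), Pd(dppf)Cl2 (5 mol%), KOAc (3 equiv), 1,4-dioxane, 85 °C
Reagents that add atoms: bis(pinacolato)diboron, CC1(C)OB(OC1(C)C)B1OC(C)(C)C(C)(C)O1
Why: Miyaura borylation of the aryl bromide; acetate is too weak a base to disturb the carbonate, the acetals or the Z-acrylamide.

Step 8
Reactants: 16 (Z)-3-iodoacrylic acid; 17 tert-butyl (4-aminobutyl)carbamate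
Product: 18 tert-butyl {4-[(Z)-3-iodoprop-2-enamido]butyl}carbamate
Conditions: EDC·HCl, HOBt, CH2Cl2, −10 → 0 °C (acid pre-activated, amine added last)
Reagents that add atoms: none
Why: carbodiimide amide coupling at low temperature should retain the Z geometry and outrun addition–elimination of the amine at the β-carbon.

Step 9
Reactants: 15 aryl boronate; 18 tert-butyl {4-[(Z)-3-iodoprop-2-enamido]butyl}carbamate
Product: 19 tert-butyl 4-[(Z)-3-({4-[(tert-butoxycarbonyl)amino]butyl}amino)-3-oxoprop-1-enyl]-2-{8-[(Z)-3-[(3,3-diethoxypropyl)amino]-3-oxoprop-1-enyl]-1,4-dioxaspiro[4.5]decan-8-yl}phenyl carbonate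
Conditions: Pd(PPh3)4 (5 mol%), K3PO4 (3 equiv), THF/H2O (10:1), 40 °C, degassed
Reagents that add atoms: none
Why: Suzuki–Miyaura coupling of an aryl boronate with an alkenyl iodide proceeds with retention of alkene geometry and should deliver the Z-cinnamamide; partial loss of the aryl carbonate would be harmless because step 10 removes it.

Step 10
Reactants: 19 fully protected bis-Z-enamide
Product: 20 (Z)-N-(4-ammoniobutyl)-3-{4-hydroxy-3-[4-oxo-1-{(Z)-3-oxo-3-[(3-oxopropyl)amino]prop-1-enyl}cyclohexyl]phenyl}prop-2-enamide trifluoroacetate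
Conditions: TFA/CH2Cl2/H2O (5:4:1), anisole, 0 °C → rt; evaporation, used crude
Reagents that add atoms: water, O; trifluoroacetic acid, OC(=O)C(F)(F)F
Why: one acid treatment should remove the N-Boc and O-Boc groups and hydrolyse both the diethyl acetal and the dioxolane, while the amine stays protonated and cannot condense with the freed aldehyde.

Step 11
Reactants: 20 amino aldehyde trifluoroacetate
Product: 22 achiral macrocyclic keto phenol amine (20-membered bis-Z-enamide ring spiro-linked to cyclohexan-4-one), via macrocyclic imine 21 (not isolated)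
Conditions: syringe-pump addition of 20 to NaBH(OAc)3 (4 equiv), i-Pr2NEt (1.2 equiv), AcOH (2 equiv), CH2Cl2/MeCN, final 1 mM, rt; NaHCO3 work-up
Reagents that add atoms: none
Why: intramolecular reductive amination, in which the aldehyde condenses with the primary amine much faster than the ring ketone does, imine formation is reversible and triacetoxyborohydride reduces only the iminium ion, should form the secondary amine and the 20-membered ring at its most flexible site.

Step 12
Reactants: 22 achiral macrocyclic keto phenol amine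
Product: 24 target: (4aR,9bS)-cis-fused macrocyclic 1,2,4,4a-tetrahydrodibenzofuran-3(9bH)-one (CNP0159470.1), via enone 23 (not isolated)
Conditions: Old Yellow Enzyme-family flavin ene-reductase (FMN form, no NAD(P)H; variant chosen from a panel for the pro-S arm), O2 (air), catalase, KPi buffer pH 7.5/DMSO (9:1), 22 at 2 mM, 45 °C, dark
Reagents that add atoms: none
Why: Proposed new method: the flavoenzyme, run without nicotinamide in its oxidative direction, binds the C3 carbonyl of 22, an active-site tyrosine removes an α-proton of one CH2CH2 arm while the anti β-hydride passes to FMN (reoxidised by O2), and the resulting (S)-enone 23 is trapped at once by its ortho-phenol. The closest known reaction types are the ene-reductase-catalysed aerobic desymmetrising desaturation of 4,4-disubstituted cyclohexanones to γ-quaternary cyclohexenones and the spontaneous phenol oxa-Michael closure of 4-(2-hydroxyaryl)cyclohexenones; their coupling in one flask, on a macrocycle, is what is new. The dihydrofuran ring closes by 5-exo-trig conjugate addition of the phenol oxygen to the enone β-carbon (the future C4a). C9b (S) is set under catalyst control, the enzyme distinguishing the two enantiotopic arms of the mirror-symmetric ketone through the unlike aryl and Z-alkenyl groups on the two ring faces (an enantiocomplementary variant would give the antipode), and C4a (R) follows under substrate control because the O–C5a–C9a–C9b tether can reach only the face that carries the aryl group (cis fusion). The step needs arm selectivity, mono-desaturation and chemoselectivity among three conjugated alkenes: fast intramolecular trapping removes 23 before a second desaturation to the achiral dienone (the only racemising pathway) can compete, the arm left in 24 is the one the enzyme disfavours, amide-conjugated alkenes are neither ene-reductase substrates nor competitive Michael acceptors (the enone is far more electrophilic than the neopentylic Z-acrylamide that is also 5-exo to the phenol), and darkness prevents flavin-sensitised Z-to-E isomerisation.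

**Compound list**

1 | 2-(5-bromo-2-methoxyphenyl)acetonitrile | N#CCc1cc(Br)ccc1OC | starting material
2 | methyl acrylate | C=CC(=O)OC | starting material
3 | dimethyl 4-(5-bromo-2-methoxyphenyl)-4-cyanoheptanedioate | COC(=O)CCC(C#N)(CCC(=O)OC)c1cc(Br)ccc1OC | intermediate
4 | methyl 5-(5-bromo-2-methoxyphenyl)-5-cyano-2-oxocyclohexane-1-carboxylate (racemic, keto–enol mixture) | COC(=O)C1CC(C#N)(c2cc(Br)ccc2OC)CCC1=O | intermediate
5 | 1-(5-bromo-2-methoxyphenyl)-4-oxocyclohexane-1-carbonitrile | N#CC1(CCC(=O)CC1)c1cc(Br)ccc1OC | intermediate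
6 | 5-bromo-2-imino-2H-spiro[benzofuran-3,1'-cyclohexan]-4'-one (hydrobromide in the flask) | N=C1Oc2ccc(Br)cc2C12CCC(=O)CC2 | intermediate
7 | 5-bromo-2H-spiro[benzofuran-3,1'-cyclohexane]-2,4'-dione | O=C1Oc2ccc(Br)cc2C12CCC(=O)CC2 | intermediate
8 | 5-bromo-2H-dispiro[benzofuran-3,1'-cyclohexane-4',2''-[1,3]dioxolan]-2-one | O=C1Oc2ccc(Br)cc2C12CCC3(CC2)OCCO3 | intermediate
9 | 5-bromo-2H-dispiro[benzofuran-3,1'-cyclohexane-4',2''-[1,3]dioxolan]-2-ol (racemic lactol) | OC1Oc2ccc(Br)cc2C12CCC3(CC2)OCCO3 | intermediate
10 | [bis(2,2,2-trifluoroethoxy)phosphoryl]acetic acid | OC(=O)CP(=O)(OCC(F)(F)F)OCC(F)(F)F | starting material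
11 | 3,3-diethoxypropan-1-amine | CCOC(CCN)OCC | starting material
12 | 2-[bis(2,2,2-trifluoroethoxy)phosphoryl]-N-(3,3-diethoxypropyl)acetamide | CCOC(CCNC(=O)CP(=O)(OCC(F)(F)F)OCC(F)(F)F)OCC | intermediate
13 | potassium 4-bromo-2-{8-[(Z)-3-[(3,3-diethoxypropyl)amino]-3-oxoprop-1-enyl]-1,4-dioxaspiro[4.5]decan-8-yl}phenolate | CCOC(CCNC(=O)/C=C\C1(CCC2(CC1)OCCO2)c3cc(Br)ccc3[O-])OCC.[K+] | intermediate
14 | tert-butyl 4-bromo-2-{8-[(Z)-3-[(3,3-diethoxypropyl)amino]-3-oxoprop-1-enyl]-1,4-dioxaspiro[4.5]decan-8-yl}phenyl carbonate | CCOC(CCNC(=O)/C=C\C1(CCC2(CC1)OCCO2)c3cc(Br)ccc3OC(=O)OC(C)(C)C)OCC | intermediate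
15 | tert-butyl 2-{8-[(Z)-3-[(3,3-diethoxypropyl)amino]-3-oxoprop-1-enyl]-1,4-dioxaspiro[4.5]decan-8-yl}-4-(4,4,5,5-tetramethyl-1,3,2-dioxaborolan-2-yl)phenyl carbonate | CCOC(CCNC(=O)/C=C\C1(CCC2(CC1)OCCO2)c3cc(B4OC(C)(C)C(C)(C)O4)ccc3OC(=O)OC(C)(C)C)OCC | intermediate
16 | (Z)-3-iodoacrylic acid | OC(=O)/C=C\I | starting material
17 | tert-butyl (4-aminobutyl)carbamate | CC(C)(C)OC(=O)NCCCCN | starting material
18 | tert-butyl {4-[(Z)-3-iodoprop-2-enamido]butyl}carbamate | CC(C)(C)OC(=O)NCCCCNC(=O)/C=C\I | intermediate
19 | tert-butyl 4-[(Z)-3-({4-[(tert-butoxycarbonyl)amino]butyl}amino)-3-oxoprop-1-enyl]-2-{8-[(Z)-3-[(3,3-diethoxypropyl)amino]-3-oxoprop-1-enyl]-1,4-dioxaspiro[4.5]decan-8-yl}phenyl carbonate | CCOC(CCNC(=O)/C=C\C1(CCC2(CC1)OCCO2)c3cc(/C=C\C(=O)NCCCCNC(=O)OC(C)(C)C)ccc3OC(=O)OC(C)(C)C)OCC | intermediate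
20 | (Z)-N-(4-ammoniobutyl)-3-{4-hydroxy-3-[4-oxo-1-{(Z)-3-oxo-3-[(3-oxopropyl)amino]prop-1-enyl}cyclohexyl]phenyl}prop-2-enamide trifluoroacetate | O=CCCNC(=O)/C=C\C1(CCC(=O)CC1)c2cc(/C=C\C(=O)NCCCC[NH3+])ccc2O.[O-]C(=O)C(F)(F)F | intermediate
21 | macrocyclic imine: as 22, with C=N between the propyl-chain terminus and the butylamine nitrogen | O=C1CCC2(CC1)/C=C\C(=O)NCCC=NCCCCNC(=O)/C=C\c3ccc(O)c2c3 | intermediate
22 | achiral macrocyclic keto phenol amine: cyclohexan-4-one whose C1 carries a 2-hydroxyphenyl ring and a (Z)-CH=CH–C(=O)NH(CH2)3NH(CH2)4NHC(=O)–CH=CH-(Z) chain that ends at C5 of that phenyl ring (20-membered ring) | O=C1CCC2(CC1)/C=C\C(=O)NCCCNCCCCNC(=O)/C=C\c3ccc(O)c2c3 | intermediate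
23 | (S)-enone: 22 with a C=C bond between the α- and β-carbons of the pro-S arm (4,4-disubstituted cyclohex-2-enone, free phenol) | O=C1CC[C@@]2(/C=C\C(=O)NCCCNCCCCNC(=O)/C=C\c3ccc(O)c2c3)C=C1 | intermediate
24 | target CNP0159470.1: (4aR,9bS)-cis-fused 1,2,4,4a-tetrahydrodibenzofuran-3(9bH)-one whose (Z)-CH=CH–C(=O)NH(CH2)3NH(CH2)4NHC(=O)–CH=CH-(Z) chain bridges C9b and C8 | O=C1CC[C@]23/C=C\C(=O)NCCCNCCCCNC(=O)/C=C\c4ccc(c2c4)O[C@@H]3C1 | target

**Step count**

Total step count: 12. Longest linear sequence: 10 steps (steps 1–4, 6, 7, 9–12).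

**Steps most likely to fail, with fallbacks**

1. Step 12 (Proposed new method). What may go wrong: too little turnover of the bulky spiro-macrocyclic ketone in the enzyme pocket, weak discrimination of the two enantiotopic arms, or further oxidation of the product. Fallback with known chemistry, setting out from 22 and coming back at 24: non-enzymatic aerobic palladium(II) dehydrogenation of the cyclohexanone (Pd(DMSO)2(TFA)2, O2, AcOH, 60–80 °C, stopped at partial conversion) should give the racemic enone, which closes spontaneously by oxa-Michael addition to the racemic ring-closed ketone F1 (24 together with its mirror image). The enantiomers are then separated by preparative chromatography on a chiral stationary phase (SFC), which returns to the route at 24.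

2. Step 11. What may go wrong: oligomerisation or double alkylation during imine formation and reduction, or competing amination of the ring ketone. The fallback sets out from 15 and 18 and comes back at 22; it forms the amine intermolecularly and closes the ring at the aryl–alkenyl bond instead. Hydrolysis of both acetals of 15 (Amberlyst-15, acetone/H2O, rt) should give the keto aldehyde boronate F2, and 18 is N-deprotected (TFA, CH2Cl2, 0 °C) to the ammonium trifluoroacetate F3. Reductive amination of F2 with F3 (NaBH(OAc)3, i-Pr2NEt, DCE), followed in the same flask by Boc2O, should give the N-Boc amine F4, which carries both the boronate and the Z-iodoalkene. An intramolecular Suzuki–Miyaura coupling under high dilution (Pd(PPh3)4, K3PO4, THF/H2O, 2 mM, 45 °C) then closes the ring to the doubly Boc-protected macrocycle F5. TFA/CH2Cl2/H2O removes both Boc groups and returns to the route at 22.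

3. Step 6. What may go wrong: slow olefination of the hindered, lactol-masked aldehyde with erosion of Z selectivity on warming, or oxa-Michael closure of the phenoxide before it is capped. The fallback sets out from 9 and comes back at 14; it makes the Z-alkene first and the amide second. Stork–Zhao olefination of the lactol-derived aldehyde (Ph3P+CH2I I−, NaHMDS, THF/DMPU, −78 °C), with Boc2O capping of the phenoxide in the same flask, should give the Z-iodoalkene carbonate F6. Palladium-catalysed aminocarbonylation of the alkenyl iodide with amine 11 (CO 1 atm, Pd(PPh3)2Cl2, Et3N, DMF, 40 °C) should proceed with retention and in preference to the aryl bromide, and returns to the route at 14.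

**Further compounds**

F1 | step 12 | racemic ring-closed ketone (1:1 mixture of 24 and its (4aS,9bR) enantiomer) | O=C1CC[C@]23/C=C\C(=O)NCCCNCCCCNC(=O)/C=C\c4ccc(c2c4)O[C@@H]3C1.O=C1CC[C@@]23/C=C\C(=O)NCCCNCCCCNC(=O)/C=C\c4ccc(c2c4)O[C@H]3C1
F2 | step 11 | tert-butyl 2-[4-oxo-1-{(Z)-3-oxo-3-[(3-oxopropyl)amino]prop-1-enyl}cyclohexyl]-4-(4,4,5,5-tetramethyl-1,3,2-dioxaborolan-2-yl)phenyl carbonate | O=CCCNC(=O)/C=C\C1(CCC(=O)CC1)c2cc(B3OC(C)(C)C(C)(C)O3)ccc2OC(=O)OC(C)(C)C
F3 | step 11 | 4-[(Z)-3-iodoprop-2-enamido]butan-1-aminium trifluoroacetate | [NH3+]CCCCNC(=O)/C=C\I.[O-]C(=O)C(F)(F)F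
F4 | step 11 | N-Boc amine: F2 joined through its former aldehyde carbon to the nitrogen of F3, that nitrogen carrying Boc | O=C1CCC(CC1)(/C=C\C(=O)NCCCN(CCCCNC(=O)/C=C\I)C(=O)OC(C)(C)C)c2cc(B3OC(C)(C)C(C)(C)O3)ccc2OC(=O)OC(C)(C)C
F5 | step 11 | doubly Boc-protected macrocycle (22 with N-Boc on the secondary amine and O-Boc on the phenol) | O=C1CCC2(CC1)/C=C\C(=O)NCCCN(C(=O)OC(C)(C)C)CCCCNC(=O)/C=C\c3ccc(OC(=O)OC(C)(C)C)c2c3
F6 | step 6 | tert-butyl 4-bromo-2-{8-[(Z)-2-iodoethenyl]-1,4-dioxaspiro[4.5]decan-8-yl}phenyl carbonate | I/C=C\C1(CCC2(CC1)OCCO2)c3cc(Br)ccc3OC(=O)OC(C)(C)C
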